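**Plan**
- Ring A is the heptyl-bearing benzoic acid ring (C1 carboxyl, C2 heptyl, C4 ester oxygen, C6 hydroxyl); ring B is the orsellinoyl ring. The first cut is the depside ester bond between the C4 oxygen of ring A and the carbonyl carbon of ring B.
- The second cut removes the C2–heptyl and C1–carboxyl bonds of ring A together. C1 lies between the heptyl carbon C2 and the oxygen-bearing C6, which is the 1,2,3-pattern left when a carbon nucleophile and then an electrophile add across a 3-alkoxybenzyne.
- Forward, 1-fluoro-3,5-dimethoxybenzene becomes a bromofluoro bis(methoxymethyl) ether. Magnesium, heptylmagnesium bromide and carbon dioxide then place both carbon substituents in one flask, and benzyl ester formation and acetal removal follow.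
- Ring B is taken from orsellinic acid as its di-O-benzyl acid and joined to the free C4 hydroxyl of ring A. One hydrogenolysis removes all three benzyl groups.
- Both benzene rings are bought and no ring is formed. The target has no stereocentre, so only regiochemistry has to be controlled.

Key step: step 5

Step 1
Reactants: 1 1-fluoro-3,5-dimethoxybenzene
Product: 2 5-fluorobenzene-1,3-diol
Conditions: BBr3 (3 equiv), CH2Cl2, −78 °C → rt; then H2O
Reagents that add atoms: none
Why: Lewis-acid cleavage of aryl methyl ethers (BBr3 demethylation), in which boron binds the ether oxygen and bromide removes the methyl group by SN2 attack while the C–F bond is untouched.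

Step 2
Reactants: 2 5-fluorobenzene-1,3-diol
Product: 3 1-fluoro-3,5-bis(methoxymethoxy)benzene
Conditions: MOMCl (3 equiv), iPr2NEt (4 equiv), CH2Cl2, 0 °C → rt
Reagents that add atoms: chloromethyl methyl ether, COCCl
Why: O-alkylation of both phenols by the reactive α-chloro ether under amine base (methoxymethyl protection) should give acetals that tolerate Grignard reagents and later serve as chelating groups.

Step 3
Reactants: 3 1-fluoro-3,5-bis(methoxymethoxy)benzene
Product: 4 2-bromo-1-fluoro-3,5-bis(methoxymethoxy)benzene
Conditions: NBS (1.0 equiv), MeCN, 0 °C → rt, dark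
Reagents that add atoms: N-bromosuccinimide, O=C1CCC(=O)N1Br
Why: Electrophilic aromatic bromination; every free position is ortho or para to both acetal oxygens, but C4 is shielded between two OCH2OMe groups whereas the equivalent C2 and C6 have only the small fluorine on one side, so monobromination should occur between fluorine and oxygen.

Step 4
Reactants: 5 1-bromoheptane
Product: 6 heptylmagnesium bromide (titrated solution in THF)
Conditions: Mg turnings, I2 (cat.), THF, reflux
Reagents that add atoms: magnesium, [Mg]
Why: Grignard formation by insertion of magnesium into a primary C–Br bond.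

Step 5
Reactants: 4 2-bromo-1-fluoro-3,5-bis(methoxymethoxy)benzene, 6 heptylmagnesium bromide
Product: 10 2-heptyl-4,6-bis(methoxymethoxy)benzoic acid, via 2-fluoroarylmagnesium bromide 7 (not isolated), via 3,5-bis(methoxymethoxy)benzyne 8 (not isolated), via 2-heptylarylmagnesium bromide 9 (not isolated)
Conditions: Mg turnings (2 equiv), 6 (3.5 equiv), THF, 65 °C, slow addition of 4; then CO2 (dry gas), −20 °C → rt; then cold 1 M HCl to pH 3
Reagents that add atoms: carbon dioxide, O=C=O
Why: Magnesium inserts into the C–Br bond of 4 to give 7, which at reflux loses MgBrF to form aryne 8; heptylmagnesium bromide adds across the strained triple bond to give 9, and carbon dioxide then carboxylates the aryl–magnesium bond. This is the known carbomagnesiation of a 3-alkoxyaryne generated from an ortho-halofluoroarene, followed by electrophilic trapping of the new aryl Grignard reagent. No ring is closed and no stereocentre is formed. The selectivity required is regiochemical: the heptyl group has to bond to the aryne carbon that bore fluorine, so that magnesium, and then the carboxyl, end up next to the acetal oxygen. The flanking OCH2OMe group secures this, since it polarises and distorts the aryne towards attack at the remote carbon and stabilises the adjacent carbanion by induction and chelation of magnesium, while the second acetal, one position further away, has only a weak opposing inductive effect. Slow addition of 4 to an excess of 6 keeps 7 dilute so that it does not add to 8, and the cold, brief acidification to pH 3 spares the acetals.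

Step 6
Reactants: 10 2-heptyl-4,6-bis(methoxymethoxy)benzoic acid
Product: 11 benzyl 2-heptyl-4,6-bis(methoxymethoxy)benzoate
Conditions: BnBr (1.2 equiv), K2CO3 (1.5 equiv), DMF, rt
Reagents that add atoms: benzyl bromide, BrCc1ccccc1
Why: Carboxylate O-alkylation (SN2 at the benzylic carbon) is indifferent to the two ortho substituents because the new bond forms at oxygen, away from the shielded carbonyl carbon.

Step 7
Reactants: 11 benzyl 2-heptyl-4,6-bis(methoxymethoxy)benzoate
Product: 12 benzyl 2-heptyl-4,6-dihydroxybenzoate
Conditions: HCl (0.5 M in MeOH), THF, 40 °C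
Reagents that add atoms: none
Why: Acid-catalysed transacetalisation of the methoxymethyl ethers to methanol frees both phenols, while the di-ortho-substituted benzyl ester resists acid transesterification and, as an ester, cannot decarboxylate.

Step 8
Reactants: 13 orsellinic acid (2,4-dihydroxy-6-methylbenzoic acid)
Product: 14 benzyl 2,4-bis(benzyloxy)-6-methylbenzoate
Conditions: BnBr (3.5 equiv), K2CO3 (4 equiv), DMF, rt → 60 °C
Reagents that add atoms: benzyl bromide, BrCc1ccccc1
Why: Exhaustive Williamson-type O-benzylation; the carboxylate is alkylated first at room temperature, which blocks decarboxylation, and warming then alkylates both phenols including the chelated one.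

Step 9
Reactants: 14 benzyl 2,4-bis(benzyloxy)-6-methylbenzoate
Product: 15 2,4-bis(benzyloxy)-6-methylbenzoic acid
Conditions: KOH, DMSO–H2O, 90 °C; then 1 M HCl
Reagents that add atoms: potassium hydroxide (its oxygen becomes a carboxyl oxygen), [K+].[OH-]
Why: Saponification of a hindered ester by weakly solvated hydroxide in DMSO should proceed while the benzyl aryl ethers, inert to base, stay in place.

Step 10
Reactants: 12 benzyl 2-heptyl-4,6-dihydroxybenzoate, 15 2,4-bis(benzyloxy)-6-methylbenzoic acid
Product: 17 benzyl 4-{[2,4-bis(benzyloxy)-6-methylbenzoyl]oxy}-2-heptyl-6-hydroxybenzoate, via mixed trifluoroacetic anhydride 16 (not isolated)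
Conditions: (CF3CO)2O (4 equiv), toluene, rt
Reagents that add atoms: none
Why: Trifluoroacetic anhydride-mediated esterification, the standard assembly of para-depsides from benzyl β-resorcylates: the hindered acid is activated as its mixed anhydride and captured by the C4 hydroxyl, which is the more nucleophilic because the C6 hydroxyl is hydrogen-bonded to the neighbouring ester carbonyl and crowded by it.

Step 11
Reactants: 17 benzyl 4-{[2,4-bis(benzyloxy)-6-methylbenzoyl]oxy}-2-heptyl-6-hydroxybenzoate
Product: 18 4-[(2,4-dihydroxy-6-methylbenzoyl)oxy]-2-heptyl-6-hydroxybenzoic acid (target)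
Conditions: H2 (1 atm), 10% Pd/C (palladium on carbon), EtOAc, rt
Reagents that add atoms: none
Why: Catalytic hydrogenolysis cleaves the benzylic C–O bonds of the benzyl ester and both benzyl ethers, whereas the depside aryl ester has no benzylic C–O bond and the neutral, cold conditions avoid its hydrolysis and decarboxylation of the product.

**Compound list**
1 | 1-fluoro-3,5-dimethoxybenzene | COc1cc(F)cc(OC)c1 | starting material
2 | 5-fluorobenzene-1,3-diol | Oc1cc(O)cc(F)c1 | intermediate
3 | 1-fluoro-3,5-bis(methoxymethoxy)benzene | COCOc1cc(F)cc(OCOC)c1 | intermediate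
4 | 2-bromo-1-fluoro-3,5-bis(methoxymethoxy)benzene | COCOc1cc(F)c(Br)c(OCOC)c1 | intermediate
5 | 1-bromoheptane | CCCCCCCBr | starting material
6 | heptylmagnesium bromide | CCCCCCC[Mg]Br | intermediate
7 | [2-fluoro-4,6-bis(methoxymethoxy)phenyl]magnesium bromide | COCOc1cc(F)c([Mg]Br)c(OCOC)c1 | intermediate (not isolated)
8 | 3,5-bis(methoxymethoxy)benzyne | COCOC1=CC(OCOC)=CC#C1 | intermediate (not isolated)
9 | [2-heptyl-4,6-bis(methoxymethoxy)phenyl]magnesium bromide | CCCCCCCc1cc(OCOC)cc(OCOC)c1[Mg]Br | intermediate (not isolated)
10 | 2-heptyl-4,6-bis(methoxymethoxy)benzoic acid | CCCCCCCc1cc(OCOC)cc(OCOC)c1C(=O)O | intermediate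
11 | benzyl 2-heptyl-4,6-bis(methoxymethoxy)benzoate | CCCCCCCc1cc(OCOC)cc(OCOC)c1C(=O)OCc1ccccc1 | intermediate
12 | benzyl 2-heptyl-4,6-dihydroxybenzoate | CCCCCCCc1cc(O)cc(O)c1C(=O)OCc1ccccc1 | intermediate
13 | orsellinic acid (2,4-dihydroxy-6-methylbenzoic acid) | Cc1cc(O)cc(O)c1C(=O)O | starting material
14 | benzyl 2,4-bis(benzyloxy)-6-methylbenzoate | Cc1cc(OCc2ccccc2)cc(OCc2ccccc2)c1C(=O)OCc1ccccc1 | intermediate
15 | 2,4-bis(benzyloxy)-6-methylbenzoic acid | Cc1cc(OCc2ccccc2)cc(OCc2ccccc2)c1C(=O)O | intermediate
16 | 2,4-bis(benzyloxy)-6-methylbenzoic trifluoroacetic anhydride | Cc1cc(OCc2ccccc2)cc(OCc2ccccc2)c1C(=O)OC(=O)C(F)(F)F | intermediate (not isolated)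
17 | benzyl 4-{[2,4-bis(benzyloxy)-6-methylbenzoyl]oxy}-2-heptyl-6-hydroxybenzoate | CCCCCCCc1cc(OC(=O)c2c(C)cc(OCc3ccccc3)cc2OCc2ccccc2)cc(O)c1C(=O)OCc1ccccc1 | intermediate
18 | 4-[(2,4-dihydroxy-6-methylbenzoyl)oxy]-2-heptyl-6-hydroxybenzoic acid | CCCCCCCc1cc(OC(=O)c2c(C)cc(O)cc2O)cc(O)c1C(=O)O | target

**Step count**
Total: 11 steps. Longest linear sequence: 8 steps (1, 2, 3, 5, 6, 7, 10, 11, from compound 1 to compound 18).

**Steps most likely to fail**

Step 5. The fluoroaryl Grignard reagent 7 may add to aryne 8 and give biaryls. The alkyl Grignard reagent may reduce the aryne by hydride transfer, addition may take the reverse orientation, or insertion of magnesium into the crowded C–Br bond may stall. Surplus alkyl Grignard reagent is also carboxylated to an aliphatic acid, which is best removed after esterification in step 6. The fallback builds ring A without an aryne and sets out from 6. Kumada coupling of 6 with purchased 1-bromo-3,5-dimethoxybenzene (COc1cc(Br)cc(OC)c1) under NiCl2(dppp) catalysis in THF should give 1-heptyl-3,5-dimethoxybenzene F1. Demethylation with BBr3 should give 5-heptylbenzene-1,3-diol F2. Ortho-carboxylation with methyl magnesium carbonate (MeOMgOCO2Me) in DMF at 120 °C, the reaction that converts 5-alkylresorcinols into 6-alkyl-β-resorcylic acids, should give 2-heptyl-4,6-dihydroxybenzoic acid F3. Selective benzylation of the carboxylate (BnBr, KHCO3, DMF) comes back to the route at 12.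

Step 3. Bromination may occur between the two acetal oxygens, a second bromine may enter the very electron-rich ring, or traces of HBr may strip an acetal. The fallback introduces the halogen before the protecting groups are exchanged and sets out from 1. NBS in MeCN should give 2-bromo-1-fluoro-3,5-dimethoxybenzene F4, which can be freed of any isomer by crystallisation. BBr3 should then give 4-bromo-5-fluorobenzene-1,3-diol F5, and MOMCl with iPr2NEt comes back to the route at 4.

Step 10. The chelated C6 hydroxyl may compete for the acyl group and give the isomeric or doubly acylated ester, or acyl transfer from the di-ortho-substituted acid may be too slow. The fallback removes the need for site selection in the ester-forming step by masking the C6 hydroxyl, and sets out from 12. Silylation of the unchelated hydroxyl (TBSCl, imidazole, DMF) should give benzyl 4-[(tert-butyldimethylsilyl)oxy]-2-heptyl-6-hydroxybenzoate F6. Mitsunobu benzylation of the remaining phenol (BnOH, PPh3, DIAD) should give benzyl 2-(benzyloxy)-4-[(tert-butyldimethylsilyl)oxy]-6-heptylbenzoate F7. Bu4NF should release benzyl 2-(benzyloxy)-6-heptyl-4-hydroxybenzoate F8. With a single hydroxyl left, esterification with 15 under forcing conditions (DCC, DMAP, CH2Cl2) should give benzyl 2-(benzyloxy)-4-{[2,4-bis(benzyloxy)-6-methylbenzoyl]oxy}-6-heptylbenzoate F9. Hydrogenolysis over Pd/C removes all four benzyl groups and comes back to the route at 18.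

**Further compounds**
F1 | step 5 | 1-heptyl-3,5-dimethoxybenzene | CCCCCCCc1cc(OC)cc(OC)c1
F2 | step 5 | 5-heptylbenzene-1,3-diol | CCCCCCCc1cc(O)cc(O)c1
F3 | step 5 | 2-heptyl-4,6-dihydroxybenzoic acid | CCCCCCCc1cc(O)cc(O)c1C(=O)O
F4 | step 3 | 2-bromo-1-fluoro-3,5-dimethoxybenzene | COc1cc(F)c(Br)c(OC)c1
F5 | step 3 | 4-bromo-5-fluorobenzene-1,3-diol | Oc1cc(F)c(Br)c(O)c1
F6 | step 10 | benzyl 4-[(tert-butyldimethylsilyl)oxy]-2-heptyl-6-hydroxybenzoate | CCCCCCCc1cc(O[Si](C)(C)C(C)(C)C)cc(O)c1C(=O)OCc1ccccc1
F7 | step 10 | benzyl 2-(benzyloxy)-4-[(tert-butyldimethylsilyl)oxy]-6-heptylbenzoate | CCCCCCCc1cc(O[Si](C)(C)C(C)(C)C)cc(OCc2ccccc2)c1C(=O)OCc1ccccc1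
F8 | step 10 | benzyl 2-(benzyloxy)-6-heptyl-4-hydroxybenzoate | CCCCCCCc1cc(O)cc(OCc2ccccc2)c1C(=O)OCc1ccccc1
F9 | step 10 | benzyl 2-(benzyloxy)-4-{[2,4-bis(benzyloxy)-6-methylbenzoyl]oxy}-6-heptylbenzoate | CCCCCCCc1cc(OC(=O)c2c(C)cc(OCc3ccccc3)cc2OCc2ccccc2)cc(OCc2ccccc2)c1C(=O)OCc1ccccc1
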